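The readings were computed on assumed constants.

0.0238 M/d is the number I plan around: it is S, the target made per day in cedar's early readings, and oak's early readings give 0.0225 M/d with a larger charge. So the passage of gas into solution looks like the rate-limiting step, and I carry τ, the fill time, which is the charge divided by S: 0.925 d for the new flask, 1.30 d for cedar, 2.02 d for oak.

the same everywhere: gas phase 0.77 mM (held)

| flask | starting material | remark | time |
|---|---|---|---|
| cedar | 0.031 M | run made earlier |  |
| oak | 0.048 M | run made earlier |  |
| flask | 0.022 M |  | 2.0 d |

- cedar (time / d: target / %): 0.208: 16; 0.417: 32; 1.04: 56; 2.50: 56
- oak (time / d: target / %): 0.333: 15; 0.833: 39; 1.67: 55; 2.50: 52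

(each reading ± 2 percentage points)

- the analysis behind the earlier runs scatters by 2 percentage points, standard deviation
- at the start none of the gas phase is in solution

* amount of target at 2.0 d, in percent of the starting material charged
* concentration of dissolved gas in solution at 2.0 d, in percent of saturation

I take two extreme versions of the flask. If nothing competes, target follows the line S·t and reaches the whole charge at τ. If the plateau is a fixed share, target stops near 55%. Cedar had left the line by 1.04 d, reading 56% where the line gives 79.8%, so part of its charge was not target by then. Because the flask's τ is shorter than either run's, I expect it above that plateau and well below the whole charge. Its demand should end before 2.0 d, leaving the solution near saturation.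

The forecast says 55% and 99%, reading the plateau as “a fixed selectivity or equilibrium ceiling”.

The flask gives 64.6% of target and dissolved gas at 103% of saturation, so its target stands higher than the forecast, by 9.6 percentage points.

    gas phase ⇌ dissolved gas, rate k1*(csat - [dissolved gas]) (kL = 0.0212 /min)
    starting material + dissolved gas ⇌ target (K = 11400 /M, k = 25.2 /M/min)
    starting material → side product (k = 4.08 × 10⁻⁴ /min)

In the flask, target formation had half its turnover done by 0.332 d, with dissolved gas at 8.18% of saturation at 0.200 d, and target stood at 67.3% at 1.00 d, just past τ. Later, side product grew from 24.1% to 28.4% at 2.00 d. For the neighbour flask with 0.088 M of starting material, τ is 3.70 d, longer than 2.0 d, and the line reaches 54.1% by then; that flask gives 43.2% of target and 49.4% of side product.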